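**Strategy.** The oxolane (O1, C2 bearing the catechol ring, C3 bearing CH2OH, C4 bearing the carbinol carbon C7, C5) is traced back to a butenolide (C5 as carbonyl, C3=C4 unsaturated) that lacks only the C3–CH2 bond. The feature exploited is that the hydroxymethyl carbon on C3 and the oxygen on C7 are cis across C3–C4 and four bonds apart. A BrCH2SiMe2 group on O7 therefore delivers a CH2 radical to C3 anti to the C2 aryl group, closing a cis-fused six-membered siloxane and setting C3 and C4 in one operation. The precursor is that silyl ether of a 2-aryl-4-(aryl-hydroxymethyl)butenolide, built from two O-benzylated aldehydes and ethynyltrimethylsilane.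

Key step: step 9

Remarks
- Numbering: the target locants above (O1, C2, C3, C4, C5, C7) are used for the corresponding atoms of every intermediate.
- Descriptors: the geometry at C7 is set in step 1 and never touched, but its CIP label changes with the neighbouring group: S in 4, 5, 9 and 11–15, R in 6 and from 16 onwards. The aryl carbinol C2 is R in alkyne 9 and S from 11 onwards for the same reason.
- Assumption: (R,R)-ProPhenol is taken to direct alkynyl transfer to the Re face of an aryl aldehyde; steps 1 and 4 need opposite faces and so antipodal ligands, and the sense would be checked by Mosher ester analysis of 4 (the two ligands are exchanged if it is reversed).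
- Aldehydes 1 and 7 are catalogue compounds (the benzyl ethers of vanillin and 3,4-dihydroxybenzaldehyde).

**Step 1**
Reactants: 1 4-(benzyloxy)-3-methoxybenzaldehyde; 2 ethynyltrimethylsilane
Product: 4 (1S)-1-[4-(benzyloxy)-3-methoxyphenyl]-3-(trimethylsilyl)prop-2-yn-1-ol, via methyl[(trimethylsilyl)ethynyl]zinc 3 (not isolated)
Conditions: 2 (3 equiv), Me2Zn (3 equiv), (R,R)-ProPhenol (10 mol %), Ph3PO (20 mol %), toluene, 0 °C; then 1, 0 °C → rt
Reagents that add atoms: none
Why: Zinc–ProPhenol-catalysed enantioselective alkynylation of an aryl aldehyde, in which the dinuclear zinc complex formed from Me2Zn and the ligand binds 1 and transfers the alkynyl group of 3 to the Re face, setting C7.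

**Step 2**
Reactants: 4
Product: 5 tert-butyl({(1S)-1-[4-(benzyloxy)-3-methoxyphenyl]-3-(trimethylsilyl)prop-2-yn-1-yl}oxy)dimethylsilane
Conditions: TBSCl, imidazole, DMF, rt
Reagents that add atoms: tert-butyldimethylsilyl chloride, CC(C)(C)[Si](C)(C)Cl
Why: Silyl ether formation; the O7 silyl ether must later survive methanolic carbonate, Me2Zn, an aluminium hydride and palladium, and it ensures that only the other hydroxyl directs step 5.

**Step 3**
Reactants: 5
Product: 6 tert-butyl({(1R)-1-[4-(benzyloxy)-3-methoxyphenyl]prop-2-yn-1-yl}oxy)dimethylsilane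
Conditions: K2CO3 (cat.), MeOH/THF, rt
Reagents that add atoms: none
Why: Base-catalysed methanolysis of the alkynyl C–Si bond (protodesilylation), which leaves the secondary O–TBS ether intact; the descriptor changes only because ethynyl ranks below aryl.

**Step 4**
Reactants: 6; 7 3,4-bis(benzyloxy)benzaldehyde
Product: 9 (1R,4S)-1-[3,4-bis(benzyloxy)phenyl]-4-[4-(benzyloxy)-3-methoxyphenyl]-4-[(tert-butyldimethylsilyl)oxy]but-2-yn-1-ol, via silyloxypropynyl(methyl)zinc 8 (not isolated)
Conditions: 6 (1.5 equiv, excess recovered), Me2Zn, (S,S)-ProPhenol (20 mol %), Ph3PO (40 mol %), toluene, 0 °C; then 7, 0 °C → rt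
Reagents that add atoms: none
Why: The same zinc–ProPhenol alkynylation with the antipodal ligand, which should add 8 to the Si face of 7 and set C2 under catalyst control, since the existing C7 centre is remote from the new one.

**Step 5**
Reactants: 9
Product: 11 (1S,2Z,4S)-1-[3,4-bis(benzyloxy)phenyl]-4-[4-(benzyloxy)-3-methoxyphenyl]-4-[(tert-butyldimethylsilyl)oxy]-3-iodobut-2-en-1-ol, via cyclic sodium alkenylaluminate 10 (not isolated)
Conditions: NaAlH2(OCH2CH2OMe)2, THF, −20 → 0 °C; EtOAc; then I2, THF, −78 °C
Reagents that add atoms: iodine, II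
Why: Hydroxyl-directed trans-hydroalumination followed by iodinolysis, in which the aluminate on the free C2 oxygen delivers hydride to the proximal alkyne carbon (C3), aluminium ends on C4 in the five-membered ring of 10, and iodine replaces it with retention to give the Z iodide; the cold quench keeps 10 from losing silanolate to an allene.

**Step 6**
Reactants: 11
Product: 12 (5S)-5-[3,4-bis(benzyloxy)phenyl]-3-{(S)-[4-(benzyloxy)-3-methoxyphenyl][(tert-butyldimethylsilyl)oxy]methyl}furan-2(5H)-one
Conditions: Pd(PPh3)4 (5 mol %), CO (1 atm), K2CO3, THF, rt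
Reagents that add atoms: carbon monoxide, [C-]#[O+]
Why: Palladium-catalysed carbonylative lactonisation, in which zerovalent palladium inserts into the C4–I bond, CO inserts and the acylpalladium is captured by the C2 hydroxyl held cis by the Z alkene, so C5 enters as the lactone carbonyl; insoluble carbonate at room temperature is chosen to spare the acidic C2–H.

**Step 7**
Reactants: 12
Product: 13 (5S)-5-[3,4-bis(benzyloxy)phenyl]-3-{(S)-[4-(benzyloxy)-3-methoxyphenyl](hydroxy)methyl}furan-2(5H)-one
Conditions: HF·pyridine, pyridine, THF, 0 °C → rt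
Reagents that add atoms: none
Why: Fluoride-mediated desilylation under buffered, non-basic conditions, preferred to a basic fluoride source because the doubly activated C2–H of the 2-aryl butenolide could otherwise be removed.

**Step 8**
Reactants: 13; 14 (bromomethyl)chlorodimethylsilane
Product: 15 (5S)-5-[3,4-bis(benzyloxy)phenyl]-3-{(S)-[4-(benzyloxy)-3-methoxyphenyl]{[(bromomethyl)dimethylsilyl]oxy}methyl}furan-2(5H)-one
Conditions: imidazole, CH2Cl2, 0 °C; short silica plug, used at once
Reagents that add atoms: none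
Why: Silyl ether formation at the only free hydroxyl with a weak base; all phenols are benzylated, so nothing else is silylated or can quench the radical chain, and the hydrolytically labile ether is not stored.

**Step 9**
Reactants: 15
Product: 16 (2S,3S,4S,7R)-siloxane lactone: 2-[3,4-bis(benzyloxy)phenyl]-5-oxooxolane cis-fused at C3–C4 to the ring C3–CH2–SiMe2–O–C7(H)[4-(benzyloxy)-3-methoxyphenyl]
Conditions: Bu3SnH (1.3 equiv, syringe pump), AIBN (0.2 equiv), PhH, 80 °C, 0.01 M
Reagents that add atoms: none
Why: Bu3Sn• abstracts bromine from 15, the nucleophilic silylmethyl radical adds to C3, the electrophilic β-carbon of the butenolide, and the C4 radical, stabilised by the lactone carbonyl, takes hydrogen from Bu3SnH; this is a silicon-tethered radical cyclisation of the kind known for (bromomethyl)dimethylsilyl ethers of allylic alcohols and 2-(1-hydroxyalkyl)acrylates. The oxasilinane closes in the 6-endo mode, because the 5-exo alternative would attack the fully substituted, polarity-mismatched C4 and leave an unstabilised radical on C3. C3 is controlled by the C2 aryl group, which blocks one face of the flat butenolide so that the tethered radical enters anti to it (2,3-trans), a closure that lets the C7 aryl group lie pseudo-equatorial in a chair-like transition state. C4 is controlled by the new ring: with O7–Si–CH2 already bonded to one face of C3, hydrogen should arrive on the opposite, convex face and leave the siloxane cis-fused (3,4-cis). The step needs endo regioselectivity, anti facial selectivity and cis hydrogen delivery; alkene polarisation, the C2 aryl group and the short three-atom tether secure them, and slow addition of Bu3SnH at high dilution keeps direct reduction of the C–Br bond behind ring closure.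

**Step 10**
Reactants: 16
Product: 17 (2S,3S,4S,7R)-siloxane lactol: compound 16 with C5 reduced to CH(OH) as a mixture of anomers
Conditions: i-Bu2AlH (1.1 equiv), CH2Cl2, −78 °C
Reagents that add atoms: none
Why: Partial reduction of a γ-lactone to the lactol, the aluminium hemiacetal persisting at −78 °C until work-up; the siloxane is kept so that C4 stays locked cis while it is still next to a carbonyl.

**Step 11**
Reactants: 17
Product: 18 (2S,3S,4R,7R)-siloxane oxolane: compound 17 with C5 reduced to CH2
Conditions: Et3SiH, BF3·OEt2, CH2Cl2, −78 °C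
Reagents that add atoms: none
Why: Ionic hydrogenation of a lactol, in which BF3·OEt2 ionises the anomeric hydroxyl to the cyclic oxocarbenium ion and Et3SiH reduces it to the C5 methylene; no stereocentre is formed, and low temperature with a short reaction time keeps the benzylic C2–O1 and C7–O bonds from ionising.

**Step 12**
Reactants: 18
Product: 19 [(2S,3R,4R)-2-[3,4-bis(benzyloxy)phenyl]-4-{(R)-[4-(benzyloxy)-3-methoxyphenyl](hydroxy)methyl}oxolan-3-yl]methanol
Conditions: 30% H2O2, KF, KHCO3, THF/MeOH, rt
Reagents that add atoms: hydrogen peroxide, OO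
Why: Tamao oxidation, in which fluoride-activated silicon takes up hydroperoxide, the C3 methylene migrates from silicon to oxygen and hydrolysis of both Si–O bonds frees the CH2OH group and the C7 hydroxyl together; it follows the lactone reduction so that neither hydroxyl can translactonise and C4 cannot epimerise.

**Step 13**
Reactants: 19
Product: 20 target
Conditions: H2 (1 atm), 10% Pd/C, EtOAc, rt, stopped at full debenzylation
Reagents that add atoms: none
Why: Catalytic hydrogenolysis of the three aryl benzyl ethers, which cleave much faster than the benzylic C7–OH and C2–O1 bonds in a neutral aprotic solvent.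

**Compound list**
1 | 4-(benzyloxy)-3-methoxybenzaldehyde | COc1cc(C=O)ccc1OCc1ccccc1 | starting material
2 | ethynyltrimethylsilane | C#C[Si](C)(C)C | starting material
3 | methyl[(trimethylsilyl)ethynyl]zinc | C[Zn]C#C[Si](C)(C)C | intermediate (not isolated)
4 | (1S)-1-[4-(benzyloxy)-3-methoxyphenyl]-3-(trimethylsilyl)prop-2-yn-1-ol | COc1cc([C@H](O)C#C[Si](C)(C)C)ccc1OCc1ccccc1 | intermediate
5 | tert-butyl({(1S)-1-[4-(benzyloxy)-3-methoxyphenyl]-3-(trimethylsilyl)prop-2-yn-1-yl}oxy)dimethylsilane | COc1cc([C@H](O[Si](C)(C)C(C)(C)C)C#C[Si](C)(C)C)ccc1OCc1ccccc1 | intermediate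
6 | tert-butyl({(1R)-1-[4-(benzyloxy)-3-methoxyphenyl]prop-2-yn-1-yl}oxy)dimethylsilane | COc1cc([C@H](O[Si](C)(C)C(C)(C)C)C#C)ccc1OCc1ccccc1 | intermediate
7 | 3,4-bis(benzyloxy)benzaldehyde | O=Cc1ccc(OCc2ccccc2)c(OCc2ccccc2)c1 | starting material
8 | silyloxypropynyl(methyl)zinc (methylzinc acetylide of 6) | COc1cc([C@H](O[Si](C)(C)C(C)(C)C)C#C[Zn]C)ccc1OCc1ccccc1 | intermediate (not isolated)
9 | (1R,4S)-1-[3,4-bis(benzyloxy)phenyl]-4-[4-(benzyloxy)-3-methoxyphenyl]-4-[(tert-butyldimethylsilyl)oxy]but-2-yn-1-ol | COc1cc([C@H](O[Si](C)(C)C(C)(C)C)C#C[C@H](O)c2ccc(OCc3ccccc3)c(OCc3ccccc3)c2)ccc1OCc1ccccc1 | intermediate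
10 | cyclic sodium alkenylaluminate (five-membered ring O–Al–C4=C3–C2, two 2-methoxyethoxy groups on aluminium) | COc1cc([C@H](O[Si](C)(C)C(C)(C)C)C2=C[C@@H](c3ccc(OCc4ccccc4)c(OCc4ccccc4)c3)O[Al-]2(OCCOC)OCCOC)ccc1OCc1ccccc1.[Na+] | intermediate (not isolated)
11 | (1S,2Z,4S)-1-[3,4-bis(benzyloxy)phenyl]-4-[4-(benzyloxy)-3-methoxyphenyl]-4-[(tert-butyldimethylsilyl)oxy]-3-iodobut-2-en-1-ol | COc1cc([C@H](O[Si](C)(C)C(C)(C)C)/C(I)=C/[C@H](O)c2ccc(OCc3ccccc3)c(OCc3ccccc3)c2)ccc1OCc1ccccc1 | intermediate
12 | (5S)-5-[3,4-bis(benzyloxy)phenyl]-3-{(S)-[4-(benzyloxy)-3-methoxyphenyl][(tert-butyldimethylsilyl)oxy]methyl}furan-2(5H)-one | COc1cc([C@H](O[Si](C)(C)C(C)(C)C)C2=C[C@@H](c3ccc(OCc4ccccc4)c(OCc4ccccc4)c3)OC2=O)ccc1OCc1ccccc1 | intermediate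
13 | (5S)-5-[3,4-bis(benzyloxy)phenyl]-3-{(S)-[4-(benzyloxy)-3-methoxyphenyl](hydroxy)methyl}furan-2(5H)-one | COc1cc([C@H](O)C2=C[C@@H](c3ccc(OCc4ccccc4)c(OCc4ccccc4)c3)OC2=O)ccc1OCc1ccccc1 | intermediate
14 | (bromomethyl)chlorodimethylsilane | C[Si](C)(Cl)CBr | starting material
15 | (5S)-5-[3,4-bis(benzyloxy)phenyl]-3-{(S)-[4-(benzyloxy)-3-methoxyphenyl]{[(bromomethyl)dimethylsilyl]oxy}methyl}furan-2(5H)-one | COc1cc([C@H](O[Si](C)(C)CBr)C2=C[C@@H](c3ccc(OCc4ccccc4)c(OCc4ccccc4)c3)OC2=O)ccc1OCc1ccccc1 | intermediate
16 | (2S,3S,4S,7R)-siloxane lactone (γ-lactone cis-fused at C3–C4 to the 1,2-oxasilinane C3–CH2–SiMe2–O–C7; 2-aryl trans to the C3 methylene) | COc1cc([C@H](O4)[C@H]2C(=O)O[C@H](c3ccc(OCc5ccccc5)c(OCc5ccccc5)c3)[C@H]2C[Si]4(C)C)ccc1OCc1ccccc1 | intermediate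
17 | (2S,3S,4S,7R)-siloxane lactol (C5–OH, both anomers) | COc1cc([C@H](O4)[C@H]2C(O)O[C@H](c3ccc(OCc5ccccc5)c(OCc5ccccc5)c3)[C@H]2C[Si]4(C)C)ccc1OCc1ccccc1 | intermediate
18 | (2S,3S,4R,7R)-siloxane oxolane (C5 = CH2) | COc1cc([C@H](O4)[C@H]2CO[C@H](c3ccc(OCc5ccccc5)c(OCc5ccccc5)c3)[C@H]2C[Si]4(C)C)ccc1OCc1ccccc1 | intermediate
19 | [(2S,3R,4R)-2-[3,4-bis(benzyloxy)phenyl]-4-{(R)-[4-(benzyloxy)-3-methoxyphenyl](hydroxy)methyl}oxolan-3-yl]methanol | COc1cc([C@H](O)[C@H]2CO[C@H](c3ccc(OCc4ccccc4)c(OCc4ccccc4)c3)[C@H]2CO)ccc1OCc1ccccc1 | intermediate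
20 | 4-[(2S,3R,4R)-4-[(R)-hydroxy(4-hydroxy-3-methoxyphenyl)methyl]-3-(hydroxymethyl)oxolan-2-yl]benzene-1,2-diol | COc1cc([C@H](O)[C@H]2CO[C@H](c3ccc(O)c(O)c3)[C@H]2CO)ccc1O | target

**Step count and risk**
Total: 13 steps. Longest linear sequence: 13 steps (from 1).

Steps most likely to fail:

1. Step 9. The silylmethyl radical may be reduced by Bu3SnH before it cyclises, or hydrogen may be delivered to the wrong face of the C4 radical, giving the trans-fused ring. The fallback delivers the same carbon by a polar route. Setting out from alcohol 13, copper-catalysed conjugate addition of (isopropoxydimethylsilyl)methylmagnesium chloride (excess, CuBr·SMe2 cat., THF, −40 °C) should add anti to the C2 aryl group; the first equivalent forms the O7 magnesium alkoxide, a poor leaving group. Kinetic protonation of the enolate at −78 °C, anti to the new C3 substituent, should give the 3,4-cis isopropoxysilyl lactone F1. Acid-catalysed exchange (PPTS, PhH) of isopropoxide for the cis-disposed C7 hydroxyl then closes the siloxane and returns to 16.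

2. Step 11. The Lewis acid may ionise the benzylic C2–O1 or C7–O bond in competition with oxocarbenium formation, causing epimerisation at C2 or reductive loss of oxygen. The fallback avoids cations altogether. Setting out from lactone 16, thionation with Lawesson's reagent (toluene, 100 °C) gives the thionolactone F2, and radical desulfurisation with Ph3SnH and AIBN (toluene, reflux) reduces C5 to the methylene, returning to 18 and bypassing 17.

3. Step 4. Catalyst control may be incomplete with the bulky chiral alkyne, and addition to the electron-rich aldehyde may be slow. The fallback sets C2 by reduction instead of C–C bond formation. Setting out from 6 and 7, the lithium acetylide of 6 (n-BuLi, THF, −78 °C) adds to 7 to give the C2-epimeric propargylic alcohols F3; MnO2 (CH2Cl2) oxidises them to the ynone F4; Midland reduction with (R)-Alpine-Borane (from (+)-α-pinene and 9-borabicyclo[3.3.1]nonane; THF, rt), in which the alkynyl group is the small substituent, returns to 9.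

**Further compounds**
F1 | step 9 | (2S,3S,4S,7R)-2-[3,4-bis(benzyloxy)phenyl]-5-oxooxolane bearing CH2SiMe2(O-i-Pr) on C3 and (R)-[4-(benzyloxy)-3-methoxyphenyl](hydroxy)methyl on C4 | COc1cc([C@H](O)[C@H]2C(=O)O[C@H](c3ccc(OCc4ccccc4)c(OCc4ccccc4)c3)[C@H]2C[Si](C)(C)OC(C)C)ccc1OCc1ccccc1
F2 | step 11 | thionolactone analogue of 16 (C5=S) | COc1cc([C@H](O4)[C@H]2C(=S)O[C@H](c3ccc(OCc5ccccc5)c(OCc5ccccc5)c3)[C@H]2C[Si]4(C)C)ccc1OCc1ccccc1
F3 | step 4 | (4S)-1-[3,4-bis(benzyloxy)phenyl]-4-[4-(benzyloxy)-3-methoxyphenyl]-4-[(tert-butyldimethylsilyl)oxy]but-2-yn-1-ol, both C1 epimers | COc1cc([C@H](O[Si](C)(C)C(C)(C)C)C#CC(O)c2ccc(OCc3ccccc3)c(OCc3ccccc3)c2)ccc1OCc1ccccc1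
F4 | step 4 | (4S)-1-[3,4-bis(benzyloxy)phenyl]-4-[4-(benzyloxy)-3-methoxyphenyl]-4-[(tert-butyldimethylsilyl)oxy]but-2-yn-1-one | COc1cc([C@H](O[Si](C)(C)C(C)(C)C)C#CC(=O)c2ccc(OCc3ccccc3)c(OCc3ccccc3)c2)ccc1OCc1ccccc1
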